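**Retrosynthetic overview**

1. The only ring is the 42-membered lactone (C1–C41 plus O41). It is closed last, at C18–C19, by an intramolecular boron aldol reaction. The enabling feature is the C17(OH)–C18(CH3)–C19(OH) anti,syn triad in which C19 is allylic to the (Z)-C20=C21 trisubstituted alkene: C17 can be carried as an ethyl ketone and C19 as a 2-methyl-enal with no α-hydrogen.
2. After the ring closure, a hydroxyl-directed anti reduction sets C17 and a global desilylation gives the target.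
3. The seco ester comes from the northern acid C1–C18 and the southern alcohol C19–C50 (esterification at O41). The southern alcohol comes from the western alkyne C19–C39 and the eastern epoxide C40–C50 (alkyne–epoxide opening, then semi-hydrogenation to the 38Z alkene).
4. The northern all-anti polyol and the western 1,5,9-triol are both built by dithiane anion-relay linchpin couplings onto one common epoxy dithiane, which is C5–C12 in the north and C21–C28 in the west. In the north the dithianes become ketones (C9, C13 reduced anti; C17 kept); in the west they become CH2 (C25, C29).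
5. The eastern epoxide comes from an Ipc-boron syn aldol of a C42–C50 ethyl ketone with chloroacetaldehyde, a syn reduction and epoxide closure.

Key step: step 39

Remark on numbering: carbons carry the macrolide numbers (C1 lactone carbonyl, C41 lactone carbinol, C42–C50 side chain; methyls on C4, C18, C20, C42). CIP descriptors are quoted only for small compounds; for large intermediates the SMILES in the compound list defines every centre.

Assumption: the sense of induction of Ipc2BOTf is taken from acyclic ethyl ketone/aldehyde aldols, the reagent made from (+)-α-pinene sending the (Z)-enolate to the aldehyde Si face; the antipodal reagent would be used if the sense proved the reverse.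

**Shared building blocks (epoxide 4 and common epoxy dithiane 9)**

Step 1
Reactants: 1 but-3-en-1-ol
Product: 2 4-methoxybenzyl but-3-enyl ether
Conditions: NaH, PMBCl, n-Bu4NI (cat.), THF/DMF, 0 °C to rt
Reagents that add atoms: 4-methoxybenzyl chloride, COc1ccc(CCl)cc1
Why: Williamson etherification of a primary alkoxide; no stereocentre is involved.

Step 2
Reactants: 2 4-methoxybenzyl but-3-enyl ether
Product: 3 rac-2-[2-(4-methoxybenzyloxy)ethyl]oxirane
Conditions: mCPBA, NaHCO3, CH2Cl2, 0 °C to rt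
Reagents that add atoms: 3-chloroperoxybenzoic acid, OOC(=O)c1cccc(Cl)c1
Why: Prilezhaev epoxidation of the terminal alkene gives the racemic epoxide.

Step 3
Reactants: 3 rac-2-[2-(4-methoxybenzyloxy)ethyl]oxirane
Product: 4 (S)-2-[2-(4-methoxybenzyloxy)ethyl]oxirane
Conditions: (S,S)-(salen)Co(OAc) (0.5 mol%), H2O (0.55 equiv), THF, 0 °C to rt
Reagents that add atoms: none
Why: Jacobsen hydrolytic kinetic resolution, in which the (S,S)-catalyst hydrolyses the (R)-epoxide and leaves (S)-4, the source of C7 and of C23.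

Step 4
Reactants: 5 2-(tert-butyldimethylsilyl)-1,3-dithiane; 4 (S)-2-[2-(4-methoxybenzyloxy)ethyl]oxirane; 6 (S)-epichlorohydrin
Product: 9 common epoxy dithiane, 2-[(2S)-2-(tert-butyldimethylsilyloxy)-4-(4-methoxybenzyloxy)butyl]-2-[(2S)-oxiran-2-ylmethyl]-1,3-dithiane, via O-silylated 2-lithiodithiane 7 (not isolated), via lithium chloro-alkoxide 8 (not isolated)
Conditions: 5, t-BuLi, Et2O, −78 to −45 °C; 4, −78 to −25 °C; then HMPA, 6, −78 °C to rt
Reagents that add atoms: none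
Why: Smith three-component anion-relay linchpin coupling (opening of 4 at its CH2 terminus, HMPA-triggered 1,4-Brook rearrangement of TBS to the new alkoxide, opening of (S)-epichlorohydrin at its epoxide CH2 and 3-exo-tet closure with loss of chloride), so both centres come from the chiral pool and the one epoxide serves as C5–C12 of the northern acid and as C21–C28 of the western alkyne.

**Northern acid (C1–C18)**

Step 5
Reactants: 10 propanal; 11 propane-1,3-dithiol
Product: 12 2-ethyl-1,3-dithiane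
Conditions: BF3·OEt2 (cat.), CH2Cl2, 0 °C to rt
Reagents that add atoms: none
Why: Lewis-acid dithioacetalisation gives the masked C17 acyl anion (Corey–Seebach umpolung) that carries C18 and its methyl.

Step 6
Reactants: 12 2-ethyl-1,3-dithiane; 13 (R)-epichlorohydrin
Product: 15 (R)-2-ethyl-2-(oxiran-2-ylmethyl)-1,3-dithiane, via lithium chloro-alkoxide 14 (not isolated)
Conditions: n-BuLi, THF, −30 °C; 13, −78 °C to rt
Reagents that add atoms: none
Why: Corey–Seebach alkylation in which the 2-lithiodithiane opens the epoxide at its CH2 terminus and the alkoxide then displaces chloride (3-exo-tet), so C15 comes unchanged from the chiral pool.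

Step 7
Reactants: 5 2-(tert-butyldimethylsilyl)-1,3-dithiane; 15 (R)-2-ethyl-2-(oxiran-2-ylmethyl)-1,3-dithiane; 9 common epoxy dithiane
Product: 17 C5–C18 tris(dithiane) 11-ol (5-OPMB; 7,15-bis-OTBS; dithianes at C9, C13, C17), via O-silylated 2-lithiodithiane 16 (not isolated)
Conditions: 5, t-BuLi, Et2O, −78 to −45 °C; 15, −78 to −25 °C; then HMPA, 9, −78 to 0 °C; aq NH4Cl
Reagents that add atoms: none
Why: Anion-relay linchpin coupling in which the lithiated silyl dithiane opens 15 at its CH2 terminus, the Brook rearrangement protects O15 and gives the C13 anion 16, and this opens 9 at C12 so that O11 stays free; C15 is the centre of 15, C7 and C11 are those of 9.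

Step 8
Reactants: 17 C5–C18 tris(dithiane) 11-ol
Product: 18 C5–C18 11-hydroxy-9,13,17-trione (5-OPMB; 7,15-bis-OTBS)
Conditions: MeI, CaCO3, MeCN/H2O (9:1), 45 °C
Reagents that add atoms: water, O
Why: S-methylative dithiane hydrolysis under buffered neutral conditions unmasks the three ketones without cleaving silyl or PMB ethers or dehydrating the β-hydroxy ketones.

Step 9
Reactants: 18 C5–C18 11-hydroxy-9,13,17-trione
Product: 19 C5–C18 9,11,13-triol 17-ketone (all-anti C7–C15)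
Conditions: Me4NBH(OAc)3, MeCN/AcOH (1:1), −30 °C
Reagents that add atoms: none
Why: Evans–Saksena reduction in which the 11-OH binds the triacetoxyborohydride and delivers hydride intramolecularly to the C9 and C13 ketones through chair transition states (1,3-anti at both), while the C17 ketone, lacking a free β-hydroxyl, is not reduced.

Step 10
Reactants: 19 C5–C18 9,11,13-triol 17-ketone
Product: 20 C5–C18 ethyl ketone (5-OPMB; 7,9,11,13,15-penta-OTBS)
Conditions: TBSOTf, 2,6-lutidine, CH2Cl2, −78 to 0 °C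
Reagents that add atoms: tert-butyldimethylsilyl triflate, CC(C)(C)[Si](C)(C)OS(=O)(=O)C(F)(F)F
Why: Silylation of the three secondary alcohols with the silyl triflate and a hindered base that does not enolise the ketone.

Step 11
Reactants: 20 C5–C18 ethyl ketone PMB ether
Product: 21 C5 primary alcohol (penta-OTBS, C17 ketone)
Conditions: DDQ, CH2Cl2/pH 7 buffer, 0 °C
Reagents that add atoms: none
Why: Oxidative PMB cleavage (single-electron oxidation to the oxocarbenium ion, then hydrolysis) leaves silyl ethers and the ketone untouched.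

Step 12
Reactants: 21 C5 primary alcohol
Product: 22 C5 aldehyde (penta-OTBS, C17 ketone)
Conditions: Dess–Martin periodinane, NaHCO3, CH2Cl2, 0 °C
Reagents that add atoms: none
Why: Buffered Dess–Martin oxidation gives the β-silyloxy aldehyde without β-elimination.

Step 13
Reactants: 22 C5 aldehyde; 23 ethyltriphenylphosphonium iodide
Product: 25 (Z)-C4 vinyl iodide C4–C18, via (1-iodoethyl)triphenylphosphonium iodide 24 (not isolated)
Conditions: 23, n-BuLi, THF, rt; I2, −78 °C; NaN(SiMe3)2, −78 °C; then 22, −78 to −20 °C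
Reagents that add atoms: iodine, II
Why: Stork–Zhao-type iodo-olefination, in which the α-iodo ylide reacts with the aldehyde in preference to the ketone and kinetically places iodine cis to C6, fixing the later 4Z geometry.

Step 14
Reactants: 25 (Z)-C4 vinyl iodide; 26 acrylic acid
Product: 27 northern acid, (2E,4Z)-C1–C18 dienoic acid (penta-OTBS, C17 ethyl ketone)
Conditions: Pd(OAc)2 (10 mol%), K2CO3, n-Bu4NCl, DMF, rt; pH 4 work-up
Reagents that add atoms: none
Why: Heck reaction under Jeffery conditions, where oxidative addition with retention at C4, syn insertion of acrylate and syn β-hydride elimination give the (2E,4Z)-dienoic acid.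

**Western alkyne (C19–C39)**

Step 15
Reactants: 28 (6-bromohexyloxy)(tert-butyl)dimethylsilane; 13 (R)-epichlorohydrin
Product: 31 (R)-tert-butyldimethyl{[7-(oxiran-2-yl)heptyl]oxy}silane, via Grignard reagent 29 (not isolated), via bromomagnesium chloro-alkoxide 30 (not isolated)
Conditions: Mg, THF, rt; CuI (10 mol%), 13, −40 °C; then aq NaOH, rt
Reagents that add atoms: none
Why: Copper-catalysed Grignard opening of epichlorohydrin at its CH2 terminus and base-induced 3-exo-tet closure, so C31 comes from the chiral pool.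

Step 16
Reactants: 5 2-(tert-butyldimethylsilyl)-1,3-dithiane; 31 (R)-tert-butyldimethyl{[7-(oxiran-2-yl)heptyl]oxy}silane; 9 common epoxy dithiane
Product: 33 C21–C38 bis(dithiane) 27-ol (21-OPMB; 23,31,38-tris-OTBS; dithianes at C25, C29), via O-silylated 2-lithiodithiane 32 (not isolated)
Conditions: 5, t-BuLi, Et2O, −78 to −45 °C; 31, −78 to −25 °C; then HMPA, 9, −78 to 0 °C; aq NH4Cl
Reagents that add atoms: none
Why: Anion-relay linchpin coupling as in step 7, in which the Brook rearrangement protects O31 and the C29 anion opens the same epoxide 9 at C28; C31 is the centre of 31, C23 and C27 are those of 9.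

Step 17
Reactants: 33 C21–C38 bis(dithiane) 27-ol
Product: 34 C21–C38 bis(dithiane) (21-OPMB; 23,27,31,38-tetra-OTBS)
Conditions: TBSOTf, 2,6-lutidine, CH2Cl2, −78 to 0 °C
Reagents that add atoms: tert-butyldimethylsilyl triflate, CC(C)(C)[Si](C)(C)OS(=O)(=O)C(F)(F)F
Why: Silylation of the single free (C27) alcohol with the silyl triflate.

Step 18
Reactants: 34 C21–C38 bis(dithiane)
Product: 35 C21–C38 saturated chain (21-OPMB; 23,27,31,38-tetra-OTBS)
Conditions: Raney Ni (W-2, excess), EtOH, 60 °C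
Reagents that add atoms: none
Why: Mozingo-type Raney nickel desulfurisation turns both dithianes into the C25 and C29 methylenes, PMB and silyl ethers being stable to W-2 Raney nickel.

Step 19
Reactants: 35 C21–C38 saturated chain
Product: 36 C38 primary alcohol (21-OPMB; 23,27,31-tris-OTBS)
Conditions: HF·pyridine, pyridine, THF, 0 °C
Reagents that add atoms: none
Why: Selective desilylation, since buffered HF·pyridine cleaves the unhindered primary silyl ether much faster than the three secondary ones.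

Step 20
Reactants: 36 C38 primary alcohol
Product: 37 C38 aldehyde
Conditions: Dess–Martin periodinane, NaHCO3, CH2Cl2, 0 °C
Reagents that add atoms: none
Why: Dess–Martin oxidation of the primary alcohol to the aldehyde under buffered conditions.

Step 21
Reactants: 37 C38 aldehyde; 38 dimethyl (1-diazo-2-oxopropyl)phosphonate
Product: 40 C21–C39 terminal alkyne (21-OPMB; 23,27,31-tris-OTBS), via dimethyl (diazomethyl)phosphonate 39 (not isolated)
Conditions: K2CO3, MeOH, 0 °C to rt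
Reagents that add atoms: none
Why: Ohira–Bestmann (Seyferth–Gilbert) homologation, in which methanolysis releases the diazomethylphosphonate anion that converts the aldehyde into the C38≡C39 alkyne by an alkylidene-carbene 1,2-shift.

Step 22
Reactants: 40 C21–C39 terminal alkyne PMB ether
Product: 41 C21 primary alcohol (alkyne; tris-OTBS)
Conditions: DDQ, CH2Cl2/pH 7 buffer, 0 °C
Reagents that add atoms: none
Why: Oxidative PMB cleavage with DDQ, to which the alkyne and silyl ethers are inert.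

Step 23
Reactants: 41 C21 primary alcohol
Product: 42 C21 aldehyde (alkyne; tris-OTBS)
Conditions: Dess–Martin periodinane, NaHCO3, CH2Cl2, 0 °C
Reagents that add atoms: none
Why: Dess–Martin oxidation to the β-silyloxy aldehyde, which is used at once to avoid β-elimination.

Step 24
Reactants: 42 C21 aldehyde; 43 ethyl 2-[bis(2,2,2-trifluoroethoxy)phosphoryl]propanoate
Product: 44 ethyl (Z)-2-methyl-enoate C19–C39 (alkyne; tris-OTBS)
Conditions: 43, KN(SiMe3)2, 18-crown-6, THF, −78 °C; then 42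
Reagents that add atoms: none
Why: Still–Gennari olefination, where the electron-poor phosphonate under dissociating conditions gives kinetic Z-selectivity and so sets the C20=C21 geometry (C19 cis to C22).

Step 25
Reactants: 44 ethyl (Z)-2-methyl-enoate
Product: 45 (Z)-allylic alcohol C19–C39
Conditions: i-Bu2AlH, CH2Cl2, −78 °C; aq potassium sodium tartrate
Reagents that add atoms: none
Why: 1,2-Reduction of the enoate with i-Bu2AlH at low temperature gives the allylic alcohol without changing the alkene geometry or touching the alkyne.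

Step 26
Reactants: 45 (Z)-allylic alcohol
Product: 46 western alkyne (19-OTES; 23,27,31-tris-OTBS; C38≡C39)
Conditions: TESCl, imidazole, CH2Cl2, 0 °C
Reagents that add atoms: chlorotriethylsilane, CC[Si](Cl)(CC)CC
Why: Silylation of the primary allylic alcohol as a TES ether, chosen because it can later be removed in the presence of ten TBS ethers.

**Eastern epoxide (C40–C50)**

Step 27
Reactants: 47 (R)-propylene oxide; 48 but-3-enylmagnesium bromide
Product: 49 (R)-hept-6-en-2-ol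
Conditions: CuI (10 mol%), THF, −30 to 0 °C; aq NH4Cl
Reagents that add atoms: none
Why: Copper-catalysed Grignard opening of the epoxide at its CH2 terminus, so C49 is the centre of (R)-propylene oxide.

Step 28
Reactants: 49 (R)-hept-6-en-2-ol
Product: 50 (R)-tert-butyl(hept-6-en-2-yloxy)dimethylsilane
Conditions: TBSCl, imidazole, DMF, rt
Reagents that add atoms: tert-butyldimethylsilyl chloride, CC(C)(C)[Si](C)(C)Cl
Why: Standard Corey silylation of the secondary alcohol.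

Step 29
Reactants: 50 (R)-tert-butyl(hept-6-en-2-yloxy)dimethylsilane; 51 pent-1-en-3-one
Product: 52 (R,E)-9-(tert-butyldimethylsilyloxy)dec-4-en-3-one
Conditions: second-generation Hoveyda–Grubbs catalyst (5 mol%), CH2Cl2, 40 °C
Reagents that add atoms: none
Why: Olefin cross-metathesis of a terminal alkene with an electron-poor vinyl ketone, which is selective for the (E)-hetero-coupled enone.

Step 30
Reactants: 52 (R,E)-9-(tert-butyldimethylsilyloxy)dec-4-en-3-one
Product: 53 (R)-9-(tert-butyldimethylsilyloxy)decan-3-one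
Conditions: H2 (1 atm), Pd/C, EtOAc, rt
Reagents that add atoms: none
Why: Heterogeneous hydrogenation of the enone C=C, with the ketone and silyl ether retained.

Step 31
Reactants: 53 (R)-9-(tert-butyldimethylsilyloxy)decan-3-one; 54 chloroacetaldehyde (anhydrous monomer, distilled from the commercial aqueous solution)
Product: 57 (2R,3R,10R)-10-(tert-butyldimethylsilyloxy)-1-chloro-2-hydroxy-3-methylundecan-4-one, via (Z)-enol diisopinocampheylborinate 55 (not isolated), via boron aldolate 56 (not isolated)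
Conditions: (+)-Ipc2BOTf (from (−)-α-pinene), i-Pr2NEt, CH2Cl2, −78 °C; 54, −78 to −20 °C; then H2O2, MeOH, pH 7 buffer, 0 °C
Reagents that add atoms: none
Why: Paterson aldol, in which soft enolisation gives the (Z)-enol borinate whose chair transition state gives the 41,42-syn aldol, the (+)-Ipc ligands directing attack to the Re face of the aldehyde (41R in this compound).

Step 32
Reactants: 57 chloro aldol
Product: 59 C40–C50 epoxy alcohol (C40–C41 oxirane; 43-OH; 49-OTBS; 41,42,43-syn,syn), via syn-chloro diol 58 (not isolated)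
Conditions: Et2BOMe, NaBH4, THF/MeOH (4:1), −78 °C; then K2CO3, MeOH, rt
Reagents that add atoms: none
Why: Narasaka–Prasad reduction (external hydride on the boron chelate of the 41-hydroxy ketone gives the 41,43-syn diol) followed by base-induced 3-exo-tet closure of the 41-alkoxide onto C40.

Step 33
Reactants: 59 C40–C50 epoxy alcohol
Product: 60 eastern epoxide (C40–C41 oxirane; 43,49-bis-OTBS)
Conditions: TBSOTf, 2,6-lutidine, CH2Cl2, −78 °C
Reagents that add atoms: tert-butyldimethylsilyl triflate, CC(C)(C)[Si](C)(C)OS(=O)(=O)C(F)(F)F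
Why: Silylation of the C43 alcohol, the epoxide being stable to the silyl triflate and 2,6-lutidine at −78 °C.

**Assembly and endgame**

Step 34
Reactants: 46 western alkyne; 60 eastern epoxide
Product: 61 C19–C50 homopropargylic alcohol (41-OH; 19-OTES; 23,27,31,43,49-penta-OTBS)
Conditions: 46, n-BuLi, THF, −78 °C; BF3·OEt2; then 60, −78 °C
Reagents that add atoms: none
Why: Yamaguchi–Hirao alkynylation, in which the lithium acetylide/BF3 species opens the epoxide at its C40 terminus with C41 untouched, leaving 41-OH as the only free hydroxyl.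

Step 35
Reactants: 61 C19–C50 homopropargylic alcohol
Product: 62 southern alcohol, (20Z,38Z)-C19–C50 (41-OH)
Conditions: H2 (1 atm), Pd/CaCO3/Pb(OAc)2, quinoline, EtOAc/hexane, rt
Reagents that add atoms: none
Why: Lindlar semi-hydrogenation (syn addition) gives the 38Z alkene without reducing the trisubstituted alkene.

Step 36
Reactants: 27 northern acid; 62 southern alcohol
Product: 64 seco ester (19-OTES; C17 ethyl ketone; deca-OTBS), via mixed anhydride 63 (not isolated)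
Conditions: 27, 2,4,6-trichlorobenzoyl chloride, Et3N, THF, rt; then 62, DMAP, toluene, rt
Reagents that add atoms: none
Why: Yamaguchi esterification of the hindered C41 alcohol through the mixed anhydride and acylpyridinium, which affects neither the stereocentres nor the (2E,4Z)-diene.

Step 37
Reactants: 64 seco ester
Product: 65 seco allylic alcohol (19-OH)
Conditions: PPTS, MeOH/CH2Cl2 (1:4), 0 °C
Reagents that add atoms: none
Why: Mild acid methanolysis removes the primary allylic TES ether selectively over the secondary TBS ethers.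

Step 38
Reactants: 65 seco allylic alcohol
Product: 66 seco keto-enal (C19 (Z)-2-methyl-enal; C17 ethyl ketone)
Conditions: Dess–Martin periodinane, NaHCO3, CH2Cl2, 0 °C
Reagents that add atoms: none
Why: Buffered Dess–Martin oxidation of the allylic alcohol gives the (Z)-2-methyl-enal without Z/E isomerisation.

Step 39
Reactants: 66 seco keto-enal
Product: 69 macrocyclic aldol (42-membered lactone; C17 ketone; 19-OH; deca-OTBS), via (Z)-enol diisopinocampheylborinate 67 (not isolated), via macrocyclic boron aldolate 68 (not isolated)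
Conditions: (−)-Ipc2BOTf (from (+)-α-pinene, 5 equiv), i-Pr2NEt (8 equiv), CH2Cl2, −78 °C; 66 by syringe pump over 10 h (final 1 mM); −78 to −20 °C, 24 h; then H2O2, MeOH, pH 7 buffer, 0 °C
Reagents that add atoms: none
Why: Proposed new method: Soft enolisation of the C17 ethyl ketone by (−)-Ipc2BOTf/i-Pr2NEt should give the (Z)-enol diisopinocampheylborinate 67 regioselectively at C18 (the C16 methylene is shielded by the branched, silyloxy-bearing C15), and this persistent boron enolate adds intramolecularly to the C19 enal through a Zimmerman–Traxler chair to give aldolate 68. The closest known reaction types are the reagent-controlled Paterson syn aldol of ethyl ketones with 2-methyl-2-enals and macroaldolisations of ketone or ester enolates onto tethered aldehydes; joining the two in one ring-closing event is new. The 42-membered ring is closed in a 42-(enolexo)-exo-trig mode, the enolate carbon C18 attacking the exocyclic C19=O. C18 follows from the (Z)-enolate geometry in the chair (18,19-syn), and C19 from the Ipc ligands on boron, which direct attack to the Si face of the aldehyde (19S). The step needs regioselective enolisation, cyclisation rather than oligomerisation and retention of the 20Z enal; these are secured by the hindered C16 flank, by slow addition at 1 mM to a long-lived enol borinate, and by the absence of an α-hydrogen at C20, while the C15 silyl ether switches off competing 1,5-induction.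

Step 40
Reactants: 69 macrocyclic aldol
Product: 70 deca-TBS macrolide 17,19-diol
Conditions: Me4NBH(OAc)3, MeCN/AcOH (1:1), −30 °C
Reagents that add atoms: none
Why: Evans–Saksena reduction, in which the 19-OH delivers hydride intramolecularly to C17 through a chair transition state to give the 17,19-anti diol (17R).

Step 41
Reactants: 70 deca-TBS macrolide 17,19-diol
Product: 71 CNP0392687.1
Conditions: HF·pyridine, pyridine, THF, 0 °C to rt
Reagents that add atoms: none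
Why: Global fluoride-mediated desilylation of the ten TBS ethers under buffered conditions that spare the lactone, the allylic alcohol and the alkenes.

**Compound list**

1 | but-3-en-1-ol | C=CCCO | starting material
2 | 4-methoxybenzyl but-3-enyl ether | COc1ccc(COCCC=C)cc1 | intermediate
3 | rac-2-[2-(4-methoxybenzyloxy)ethyl]oxirane | COc1ccc(COCCC2CO2)cc1 | intermediate
4 | (S)-2-[2-(4-methoxybenzyloxy)ethyl]oxirane | COc1ccc(COCC[C@H]2CO2)cc1 | intermediate
5 | 2-(tert-butyldimethylsilyl)-1,3-dithiane | CC(C)(C)[Si](C)(C)C1SCCCS1 | starting material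
6 | (S)-epichlorohydrin | ClC[C@@H]1CO1 | starting material
7 | 2-lithio-1,3-dithiane carrying a 2-(tert-butyldimethylsilyloxy)-4-(4-methoxybenzyloxy)butyl chain (from 5 and 4) | [Li]C1(C[C@@H](O[Si](C)(C)C(C)(C)C)CCOCc2ccc(OC)cc2)SCCCS1 | intermediate
8 | lithium chloro-alkoxide from 7 and 6 (terminal CH2Cl, adjacent lithium alkoxide; dithiane; OTBS; OPMB) | ClC[C@@H](O[Li])CC1(SCCCS1)C[C@@H](O[Si](C)(C)C(C)(C)C)CCOCc1ccc(OC)cc1 | intermediate
9 | common epoxy dithiane, 2-[(2S)-2-(tert-butyldimethylsilyloxy)-4-(4-methoxybenzyloxy)butyl]-2-[(2S)-oxiran-2-ylmethyl]-1,3-dithiane (C5–C12 in the north, C21–C28 in the west) | COc1ccc(COCC[C@H](O[Si](C)(C)C(C)(C)C)CC2(SCCCS2)C[C@H]3CO3)cc1 | intermediate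
10 | propanal | CCC=O | starting material
11 | propane-1,3-dithiol | SCCCS | starting material
12 | 2-ethyl-1,3-dithiane | CCC1SCCCS1 | intermediate
13 | (R)-epichlorohydrin | ClC[C@H]1CO1 | starting material
14 | lithium (R)-1-chloro-3-(2-ethyl-1,3-dithian-2-yl)propan-2-olate | CCC1(SCCCS1)C[C@@H](O[Li])CCl | intermediate
15 | (R)-2-ethyl-2-(oxiran-2-ylmethyl)-1,3-dithiane | CCC1(SCCCS1)C[C@@H]2CO2 | intermediate
16 | C13-lithiated dithiane carrying the C14–C18 chain (15-OTBS, C17 ethyl dithiane) | [Li]C1(C[C@H](O[Si](C)(C)C(C)(C)C)CC2(CC)SCCCS2)SCCCS1 | intermediate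
17 | C5–C18 tris(dithiane) 11-ol (5-OPMB; 7,15-bis-OTBS) | COc1ccc(COCC[C@H](O[Si](C)(C)C(C)(C)C)CC2(SCCCS2)C[C@H](O)CC3(SCCCS3)C[C@H](O[Si](C)(C)C(C)(C)C)CC4(CC)SCCCS4)cc1 | intermediate
18 | C5–C18 11-hydroxy-9,13,17-trione (5-OPMB; 7,15-bis-OTBS) | COc1ccc(COCC[C@H](O[Si](C)(C)C(C)(C)C)CC(=O)C[C@H](O)CC(=O)C[C@H](O[Si](C)(C)C(C)(C)C)CC(=O)CC)cc1 | intermediate
19 | C5–C18 9,11,13-triol 17-ketone (5-OPMB; 7,15-bis-OTBS; all-anti) | COc1ccc(COCC[C@H](O[Si](C)(C)C(C)(C)C)C[C@@H](O)C[C@H](O)C[C@@H](O)C[C@H](O[Si](C)(C)C(C)(C)C)CC(=O)CC)cc1 | intermediate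
20 | C5–C18 ethyl ketone (5-OPMB; 7,9,11,13,15-penta-OTBS) | COc1ccc(COCC[C@H](O[Si](C)(C)C(C)(C)C)C[C@@H](O[Si](C)(C)C(C)(C)C)C[C@H](O[Si](C)(C)C(C)(C)C)C[C@@H](O[Si](C)(C)C(C)(C)C)C[C@H](O[Si](C)(C)C(C)(C)C)CC(=O)CC)cc1 | intermediate
21 | C5 alcohol of the C5–C18 ethyl ketone (penta-OTBS) | OCC[C@H](O[Si](C)(C)C(C)(C)C)C[C@@H](O[Si](C)(C)C(C)(C)C)C[C@H](O[Si](C)(C)C(C)(C)C)C[C@@H](O[Si](C)(C)C(C)(C)C)C[C@H](O[Si](C)(C)C(C)(C)C)CC(=O)CC | intermediate
22 | C5 aldehyde of the C5–C18 ethyl ketone (penta-OTBS) | O=CC[C@H](O[Si](C)(C)C(C)(C)C)C[C@@H](O[Si](C)(C)C(C)(C)C)C[C@H](O[Si](C)(C)C(C)(C)C)C[C@@H](O[Si](C)(C)C(C)(C)C)C[C@H](O[Si](C)(C)C(C)(C)C)CC(=O)CC | intermediate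
23 | ethyltriphenylphosphonium iodide | CC[P+](c1ccccc1)(c1ccccc1)c1ccccc1.[I-] | starting material
24 | (1-iodoethyl)triphenylphosphonium iodide | CC(I)[P+](c1ccccc1)(c1ccccc1)c1ccccc1.[I-] | intermediate
25 | (Z)-C4 vinyl iodide C4–C18 (penta-OTBS, C17 ketone) | I/C(C)=C\C[C@H](O[Si](C)(C)C(C)(C)C)C[C@@H](O[Si](C)(C)C(C)(C)C)C[C@H](O[Si](C)(C)C(C)(C)C)C[C@@H](O[Si](C)(C)C(C)(C)C)C[C@H](O[Si](C)(C)C(C)(C)C)CC(=O)CC | intermediate
26 | acrylic acid | OC(=O)C=C | starting material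
27 | northern acid, (2E,4Z)-C1–C18 dienoic acid (penta-OTBS, C17 ethyl ketone) | OC(=O)/C=C/C(C)=C\C[C@H](O[Si](C)(C)C(C)(C)C)C[C@@H](O[Si](C)(C)C(C)(C)C)C[C@H](O[Si](C)(C)C(C)(C)C)C[C@@H](O[Si](C)(C)C(C)(C)C)C[C@H](O[Si](C)(C)C(C)(C)C)CC(=O)CC | intermediate
28 | (6-bromohexyloxy)(tert-butyl)dimethylsilane | CC(C)(C)[Si](C)(C)OCCCCCCBr | starting material
29 | 6-(tert-butyldimethylsilyloxy)hexylmagnesium bromide | CC(C)(C)[Si](C)(C)OCCCCCC[Mg]Br | intermediate
30 | bromomagnesium (R)-9-(tert-butyldimethylsilyloxy)-1-chlorononan-2-olate | CC(C)(C)[Si](C)(C)OCCCCCCC[C@@H](O[Mg]Br)CCl | intermediate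
31 | (R)-tert-butyldimethyl{[7-(oxiran-2-yl)heptyl]oxy}silane | CC(C)(C)[Si](C)(C)OCCCCCCC[C@@H]1CO1 | intermediate
32 | C29-lithiated dithiane carrying the C30–C38 chain (31,38-bis-OTBS) | [Li]C1(C[C@H](O[Si](C)(C)C(C)(C)C)CCCCCCCO[Si](C)(C)C(C)(C)C)SCCCS1 | intermediate
33 | C21–C38 bis(dithiane) 27-ol (21-OPMB; 23,31,38-tris-OTBS) | COc1ccc(COCC[C@H](O[Si](C)(C)C(C)(C)C)CC2(SCCCS2)C[C@H](O)CC3(SCCCS3)C[C@H](O[Si](C)(C)C(C)(C)C)CCCCCCCO[Si](C)(C)C(C)(C)C)cc1 | intermediate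
34 | C21–C38 bis(dithiane) (21-OPMB; 23,27,31,38-tetra-OTBS) | COc1ccc(COCC[C@H](O[Si](C)(C)C(C)(C)C)CC2(SCCCS2)C[C@H](O[Si](C)(C)C(C)(C)C)CC3(SCCCS3)C[C@H](O[Si](C)(C)C(C)(C)C)CCCCCCCO[Si](C)(C)C(C)(C)C)cc1 | intermediate
35 | C21–C38 saturated chain (21-OPMB; 23,27,31,38-tetra-OTBS) | COc1ccc(COCC[C@H](O[Si](C)(C)C(C)(C)C)CCC[C@H](O[Si](C)(C)C(C)(C)C)CCC[C@H](O[Si](C)(C)C(C)(C)C)CCCCCCCO[Si](C)(C)C(C)(C)C)cc1 | intermediate
36 | C38 alcohol (21-OPMB; 23,27,31-tris-OTBS) | COc1ccc(COCC[C@H](O[Si](C)(C)C(C)(C)C)CCC[C@H](O[Si](C)(C)C(C)(C)C)CCC[C@H](O[Si](C)(C)C(C)(C)C)CCCCCCCO)cc1 | intermediate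
37 | C38 aldehyde (21-OPMB; 23,27,31-tris-OTBS) | COc1ccc(COCC[C@H](O[Si](C)(C)C(C)(C)C)CCC[C@H](O[Si](C)(C)C(C)(C)C)CCC[C@H](O[Si](C)(C)C(C)(C)C)CCCCCCC=O)cc1 | intermediate
38 | dimethyl (1-diazo-2-oxopropyl)phosphonate | COP(=O)(OC)C(=[N+]=[N-])C(C)=O | starting material
39 | dimethyl (diazomethyl)phosphonate | COP(=O)(OC)C=[N+]=[N-] | intermediate
40 | C21–C39 terminal alkyne (21-OPMB; 23,27,31-tris-OTBS) | COc1ccc(COCC[C@H](O[Si](C)(C)C(C)(C)C)CCC[C@H](O[Si](C)(C)C(C)(C)C)CCC[C@H](O[Si](C)(C)C(C)(C)C)CCCCCCC#C)cc1 | intermediate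
41 | C21 alcohol (C38≡C39 alkyne; tris-OTBS) | OCC[C@H](O[Si](C)(C)C(C)(C)C)CCC[C@H](O[Si](C)(C)C(C)(C)C)CCC[C@H](O[Si](C)(C)C(C)(C)C)CCCCCCC#C | intermediate
42 | C21 aldehyde (C38≡C39 alkyne; tris-OTBS) | O=CC[C@H](O[Si](C)(C)C(C)(C)C)CCC[C@H](O[Si](C)(C)C(C)(C)C)CCC[C@H](O[Si](C)(C)C(C)(C)C)CCCCCCC#C | intermediate
43 | ethyl 2-[bis(2,2,2-trifluoroethoxy)phosphoryl]propanoate | CCOC(=O)C(C)P(=O)(OCC(F)(F)F)OCC(F)(F)F | starting material
44 | ethyl (Z)-2-methyl-enoate C19–C39 (tris-OTBS; alkyne) | CCOC(=O)/C(C)=C\C[C@H](O[Si](C)(C)C(C)(C)C)CCC[C@H](O[Si](C)(C)C(C)(C)C)CCC[C@H](O[Si](C)(C)C(C)(C)C)CCCCCCC#C | intermediate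
45 | (Z)-allylic alcohol C19–C39 (tris-OTBS; alkyne) | OC/C(C)=C\C[C@H](O[Si](C)(C)C(C)(C)C)CCC[C@H](O[Si](C)(C)C(C)(C)C)CCC[C@H](O[Si](C)(C)C(C)(C)C)CCCCCCC#C | intermediate
46 | western alkyne C19–C39 (19-OTES; 23,27,31-tris-OTBS) | CC[Si](CC)(CC)OC/C(C)=C\C[C@H](O[Si](C)(C)C(C)(C)C)CCC[C@H](O[Si](C)(C)C(C)(C)C)CCC[C@H](O[Si](C)(C)C(C)(C)C)CCCCCCC#C | intermediate
47 | (R)-propylene oxide | C[C@@H]1CO1 | starting material
48 | but-3-enylmagnesium bromide | C=CCC[Mg]Br | starting material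
49 | (R)-hept-6-en-2-ol | C=CCCC[C@@H](C)O | intermediate
50 | (R)-tert-butyl(hept-6-en-2-yloxy)dimethylsilane | C=CCCC[C@@H](C)O[Si](C)(C)C(C)(C)C | intermediate
51 | pent-1-en-3-one | CCC(=O)C=C | starting material
52 | (R,E)-9-(tert-butyldimethylsilyloxy)dec-4-en-3-one | CCC(=O)/C=C/CCC[C@@H](C)O[Si](C)(C)C(C)(C)C | intermediate
53 | (R)-9-(tert-butyldimethylsilyloxy)decan-3-one | CCC(=O)CCCCC[C@@H](C)O[Si](C)(C)C(C)(C)C | intermediate
54 | chloroacetaldehyde | ClCC=O | starting material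
55 | (Z)-enol bis[(+)-isopinocampheyl]borinate of 53 | C/C=C(\OB([C@H]1C[C@H]2C[C@@H]([C@@H]1C)C2(C)C)[C@H]1C[C@H]2C[C@@H]([C@@H]1C)C2(C)C)CCCCC[C@@H](C)O[Si](C)(C)C(C)(C)C | intermediate
56 | O-bis[(+)-isopinocampheyl]boryl aldolate of 57 | ClC[C@H](OB([C@H]1C[C@H]2C[C@@H]([C@@H]1C)C2(C)C)[C@H]1C[C@H]2C[C@@H]([C@@H]1C)C2(C)C)[C@@H](C)C(=O)CCCCC[C@@H](C)O[Si](C)(C)C(C)(C)C | intermediate
57 | (2R,3R,10R)-10-(tert-butyldimethylsilyloxy)-1-chloro-2-hydroxy-3-methylundecan-4-one | ClC[C@H](O)[C@@H](C)C(=O)CCCCC[C@@H](C)O[Si](C)(C)C(C)(C)C | intermediate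
58 | syn,syn-chloro diol C40–C50 (40-Cl; 41,43-diol; 49-OTBS) | ClC[C@H](O)[C@@H](C)[C@H](O)CCCCC[C@@H](C)O[Si](C)(C)C(C)(C)C | intermediate
59 | C40–C50 epoxy alcohol (C40–C41 oxirane; 43-OH; 49-OTBS) | C1O[C@@H]1[C@@H](C)[C@H](O)CCCCC[C@@H](C)O[Si](C)(C)C(C)(C)C | intermediate
60 | eastern epoxide C40–C50 (C40–C41 oxirane; 43,49-bis-OTBS) | C1O[C@@H]1[C@@H](C)[C@H](O[Si](C)(C)C(C)(C)C)CCCCC[C@@H](C)O[Si](C)(C)C(C)(C)C | intermediate
61 | C19–C50 homopropargylic alcohol (41-OH; 19-OTES; penta-OTBS; C38≡C39) | CC[Si](CC)(CC)OC/C(C)=C\C[C@H](O[Si](C)(C)C(C)(C)C)CCC[C@H](O[Si](C)(C)C(C)(C)C)CCC[C@H](O[Si](C)(C)C(C)(C)C)CCCCCCC#CC[C@H](O)[C@@H](C)[C@H](O[Si](C)(C)C(C)(C)C)CCCCC[C@@H](C)O[Si](C)(C)C(C)(C)C | intermediate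
62 | southern alcohol, (20Z,38Z)-C19–C50 (41-OH; 19-OTES; penta-OTBS) | CC[Si](CC)(CC)OC/C(C)=C\C[C@H](O[Si](C)(C)C(C)(C)C)CCC[C@H](O[Si](C)(C)C(C)(C)C)CCC[C@H](O[Si](C)(C)C(C)(C)C)CCCCCC/C=C\C[C@H](O)[C@@H](C)[C@H](O[Si](C)(C)C(C)(C)C)CCCCC[C@@H](C)O[Si](C)(C)C(C)(C)C | intermediate
63 | mixed anhydride of 27 with 2,4,6-trichlorobenzoic acid | Clc1cc(Cl)c(C(=O)OC(=O)/C=C/C(C)=C\C[C@H](O[Si](C)(C)C(C)(C)C)C[C@@H](O[Si](C)(C)C(C)(C)C)C[C@H](O[Si](C)(C)C(C)(C)C)C[C@@H](O[Si](C)(C)C(C)(C)C)C[C@H](O[Si](C)(C)C(C)(C)C)CC(=O)CC)c(Cl)c1 | intermediate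
64 | seco ester (O41 acylated by 27; 19-OTES; C17 ethyl ketone; deca-OTBS) | CC[Si](CC)(CC)OC/C(C)=C\C[C@H](O[Si](C)(C)C(C)(C)C)CCC[C@H](O[Si](C)(C)C(C)(C)C)CCC[C@H](O[Si](C)(C)C(C)(C)C)CCCCCC/C=C\C[C@@H]([C@@H](C)[C@H](O[Si](C)(C)C(C)(C)C)CCCCC[C@@H](C)O[Si](C)(C)C(C)(C)C)OC(=O)/C=C/C(C)=C\C[C@H](O[Si](C)(C)C(C)(C)C)C[C@@H](O[Si](C)(C)C(C)(C)C)C[C@H](O[Si](C)(C)C(C)(C)C)C[C@@H](O[Si](C)(C)C(C)(C)C)C[C@H](O[Si](C)(C)C(C)(C)C)CC(=O)CC | intermediate
65 | seco allylic alcohol (19-OH; C17 ethyl ketone; deca-OTBS) | OC/C(C)=C\C[C@H](O[Si](C)(C)C(C)(C)C)CCC[C@H](O[Si](C)(C)C(C)(C)C)CCC[C@H](O[Si](C)(C)C(C)(C)C)CCCCCC/C=C\C[C@@H]([C@@H](C)[C@H](O[Si](C)(C)C(C)(C)C)CCCCC[C@@H](C)O[Si](C)(C)C(C)(C)C)OC(=O)/C=C/C(C)=C\C[C@H](O[Si](C)(C)C(C)(C)C)C[C@@H](O[Si](C)(C)C(C)(C)C)C[C@H](O[Si](C)(C)C(C)(C)C)C[C@@H](O[Si](C)(C)C(C)(C)C)C[C@H](O[Si](C)(C)C(C)(C)C)CC(=O)CC | intermediate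
66 | seco keto-enal (C19 (Z)-2-methyl-enal; C17 ethyl ketone; deca-OTBS) | O=C/C(C)=C\C[C@H](O[Si](C)(C)C(C)(C)C)CCC[C@H](O[Si](C)(C)C(C)(C)C)CCC[C@H](O[Si](C)(C)C(C)(C)C)CCCCCC/C=C\C[C@@H]([C@@H](C)[C@H](O[Si](C)(C)C(C)(C)C)CCCCC[C@@H](C)O[Si](C)(C)C(C)(C)C)OC(=O)/C=C/C(C)=C\C[C@H](O[Si](C)(C)C(C)(C)C)C[C@@H](O[Si](C)(C)C(C)(C)C)C[C@H](O[Si](C)(C)C(C)(C)C)C[C@@H](O[Si](C)(C)C(C)(C)C)C[C@H](O[Si](C)(C)C(C)(C)C)CC(=O)CC | intermediate
67 | (Z)-C17 enol bis[(−)-isopinocampheyl]borinate of 66 | O=C/C(C)=C\C[C@H](O[Si](C)(C)C(C)(C)C)CCC[C@H](O[Si](C)(C)C(C)(C)C)CCC[C@H](O[Si](C)(C)C(C)(C)C)CCCCCC/C=C\C[C@@H]([C@@H](C)[C@H](O[Si](C)(C)C(C)(C)C)CCCCC[C@@H](C)O[Si](C)(C)C(C)(C)C)OC(=O)/C=C/C(C)=C\C[C@H](O[Si](C)(C)C(C)(C)C)C[C@@H](O[Si](C)(C)C(C)(C)C)C[C@H](O[Si](C)(C)C(C)(C)C)C[C@@H](O[Si](C)(C)C(C)(C)C)C[C@H](O[Si](C)(C)C(C)(C)C)C/C(OB([C@@H]1C[C@@H]2C[C@H]([C@H]1C)C2(C)C)[C@@H]1C[C@@H]2C[C@H]([C@H]1C)C2(C)C)=C/C | intermediate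
68 | macrocyclic O19-bis[(−)-isopinocampheyl]boryl aldolate | CC1=C/C[C@H](O[Si](C)(C)C(C)(C)C)C[C@@H](O[Si](C)(C)C(C)(C)C)C[C@H](O[Si](C)(C)C(C)(C)C)C[C@@H](O[Si](C)(C)C(C)(C)C)C[C@H](O[Si](C)(C)C(C)(C)C)CC(=O)[C@@H](C)[C@H](OB([C@@H]2C[C@@H]3C[C@H]([C@H]2C)C3(C)C)[C@@H]2C[C@@H]3C[C@H]([C@H]2C)C3(C)C)/C(C)=C\C[C@H](O[Si](C)(C)C(C)(C)C)CCC[C@H](O[Si](C)(C)C(C)(C)C)CCC[C@H](O[Si](C)(C)C(C)(C)C)CCCCCC/C=C\C[C@@H]([C@@H](C)[C@H](O[Si](C)(C)C(C)(C)C)CCCCC[C@@H](C)O[Si](C)(C)C(C)(C)C)OC(=O)\C=C\1 | intermediate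
69 | macrocyclic aldol (42-membered lactone; C17 ketone; 19-OH; 18,19-syn; deca-OTBS) | CC1=C/C[C@H](O[Si](C)(C)C(C)(C)C)C[C@@H](O[Si](C)(C)C(C)(C)C)C[C@H](O[Si](C)(C)C(C)(C)C)C[C@@H](O[Si](C)(C)C(C)(C)C)C[C@H](O[Si](C)(C)C(C)(C)C)CC(=O)[C@@H](C)[C@H](O)/C(C)=C\C[C@H](O[Si](C)(C)C(C)(C)C)CCC[C@H](O[Si](C)(C)C(C)(C)C)CCC[C@H](O[Si](C)(C)C(C)(C)C)CCCCCC/C=C\C[C@@H]([C@@H](C)[C@H](O[Si](C)(C)C(C)(C)C)CCCCC[C@@H](C)O[Si](C)(C)C(C)(C)C)OC(=O)\C=C\1 | intermediate
70 | deca-TBS macrolide 17,19-diol | CC1=C/C[C@H](O[Si](C)(C)C(C)(C)C)C[C@@H](O[Si](C)(C)C(C)(C)C)C[C@H](O[Si](C)(C)C(C)(C)C)C[C@@H](O[Si](C)(C)C(C)(C)C)C[C@H](O[Si](C)(C)C(C)(C)C)C[C@@H](O)[C@@H](C)[C@H](O)/C(C)=C\C[C@H](O[Si](C)(C)C(C)(C)C)CCC[C@H](O[Si](C)(C)C(C)(C)C)CCC[C@H](O[Si](C)(C)C(C)(C)C)CCCCCC/C=C\C[C@@H]([C@@H](C)[C@H](O[Si](C)(C)C(C)(C)C)CCCCC[C@@H](C)O[Si](C)(C)C(C)(C)C)OC(=O)\C=C\1 | intermediate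
71 | CNP0392687.1 | CC1=C/C[C@H](O)C[C@@H](O)C[C@H](O)C[C@@H](O)C[C@H](O)C[C@@H](O)[C@@H](C)[C@H](O)/C(C)=C\C[C@H](O)CCC[C@H](O)CCC[C@H](O)CCCCCC/C=C\C[C@@H]([C@@H](C)[C@H](O)CCCCC[C@@H](C)O)OC(=O)\C=C\1 | target

**Step count and risks**

Total steps: 41. Longest linear sequence: 23 steps (steps 1–4, 16–26, 34–41).

Steps most likely to fail:

1. Step 39 (proposed new method). It may fail through enolisation toward C16 with β-elimination of the C15 silyloxy group, through oligomerisation instead of ring closure, through Z-to-E isomerisation of the enal, or through weak facial control. Fallback with known chemistry, setting out from 65: LiN(SiMe3)2 with TMSCl as internal quench (THF, −78 °C) should give the bis-trimethylsilyl derivative (C19 silyl ether, C17 silyl enol ether) F1, which is brominated in the same flask with NBS and desilylated on citric acid work-up to the α-bromo ketone allylic alcohol F2 (C18 epimers). Dess–Martin oxidation gives the bromo keto-enal F3. Slow addition of F3 to SmI2 (THF, −78 °C, 1 mM) then effects a Reformatsky macrocyclisation through a trivalent samarium enolate, a known way to close large rings; stereocontrol is then substrate-based and the C18/C19 diastereomers are separated. The route is rejoined at 69.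

2. Step 31. Facial selectivity may erode with the small, α-chloro aldehyde, chloroacetaldehyde may self-condense, and the minor aldol isomer differs from the major one only relative to the remote C49 centre and may not separate. Fallback, setting out from 50: linear hydroformylation (Rh(acac)(CO)2, Xantphos, CO/H2) gives (R)-7-(tert-butyldimethylsilyloxy)octanal F4. An Evans syn aldol with (S)-4-benzyl-3-propionyloxazolidin-2-one (n-Bu2BOTf, Et3N) gives the crystalline imide F5, with C42 and C43 set by the auxiliary. Transamidation (AlMe3, MeONHMe·HCl) gives the Weinreb amide F6, and LiCH2Cl (from ICH2Cl and MeLi·LiBr, −78 °C) gives the chloromethyl ketone F7. Narasaka–Prasad reduction of F7, now directed by the 43-OH, gives the chloro diol 58, where the route is rejoined (closure to 59 as in step 32).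

3. Step 13. The iodo-ylide may give low conversion or poor Z-selectivity, and its basicity may enolise the β-silyloxy ketone. Fallback, setting out from 22: Corey–Fuchs dibromo-olefination (CBr4, PPh3, CH2Cl2, 0 °C) gives the 1,1-dibromoalkene F8. A trans-selective Negishi monomethylation (MeZnCl, Pd(DPEphos)Cl2, THF) replaces the bromine trans to C6 and leaves the (Z)-2-bromoalkene F9. F9 enters the Heck reaction of step 14 (60 °C) and the route is rejoined at 27.

Further compounds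
F1 | step 39 | bis-trimethylsilyl derivative of 65 (19-OTMS; C17 trimethylsilyl enol ether, E/Z mixture) | C[Si](C)(C)OC/C(C)=C\C[C@H](O[Si](C)(C)C(C)(C)C)CCC[C@H](O[Si](C)(C)C(C)(C)C)CCC[C@H](O[Si](C)(C)C(C)(C)C)CCCCCC/C=C\C[C@@H]([C@@H](C)[C@H](O[Si](C)(C)C(C)(C)C)CCCCC[C@@H](C)O[Si](C)(C)C(C)(C)C)OC(=O)/C=C/C(C)=C\C[C@H](O[Si](C)(C)C(C)(C)C)C[C@@H](O[Si](C)(C)C(C)(C)C)C[C@H](O[Si](C)(C)C(C)(C)C)C[C@@H](O[Si](C)(C)C(C)(C)C)C[C@H](O[Si](C)(C)C(C)(C)C)CC(O[Si](C)(C)C)=CC
F2 | step 39 | 18-bromo seco allylic alcohol (19-OH; C17 ketone; C18 epimers) | OC/C(C)=C\C[C@H](O[Si](C)(C)C(C)(C)C)CCC[C@H](O[Si](C)(C)C(C)(C)C)CCC[C@H](O[Si](C)(C)C(C)(C)C)CCCCCC/C=C\C[C@@H]([C@@H](C)[C@H](O[Si](C)(C)C(C)(C)C)CCCCC[C@@H](C)O[Si](C)(C)C(C)(C)C)OC(=O)/C=C/C(C)=C\C[C@H](O[Si](C)(C)C(C)(C)C)C[C@@H](O[Si](C)(C)C(C)(C)C)C[C@H](O[Si](C)(C)C(C)(C)C)C[C@@H](O[Si](C)(C)C(C)(C)C)C[C@H](O[Si](C)(C)C(C)(C)C)CC(=O)C(C)Br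
F3 | step 39 | 18-bromo seco keto-enal (C18 epimers) | O=C/C(C)=C\C[C@H](O[Si](C)(C)C(C)(C)C)CCC[C@H](O[Si](C)(C)C(C)(C)C)CCC[C@H](O[Si](C)(C)C(C)(C)C)CCCCCC/C=C\C[C@@H]([C@@H](C)[C@H](O[Si](C)(C)C(C)(C)C)CCCCC[C@@H](C)O[Si](C)(C)C(C)(C)C)OC(=O)/C=C/C(C)=C\C[C@H](O[Si](C)(C)C(C)(C)C)C[C@@H](O[Si](C)(C)C(C)(C)C)C[C@H](O[Si](C)(C)C(C)(C)C)C[C@@H](O[Si](C)(C)C(C)(C)C)C[C@H](O[Si](C)(C)C(C)(C)C)CC(=O)C(C)Br
F4 | step 31 | (R)-7-(tert-butyldimethylsilyloxy)octanal | O=CCCCCC[C@@H](C)O[Si](C)(C)C(C)(C)C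
F5 | step 31 | (S)-4-benzyl-3-[(2S,3R,9R)-9-(tert-butyldimethylsilyloxy)-3-hydroxy-2-methyldecanoyl]oxazolidin-2-one | O=C1OC[C@H](Cc2ccccc2)N1C(=O)[C@@H](C)[C@H](O)CCCCC[C@@H](C)O[Si](C)(C)C(C)(C)C
F6 | step 31 | (2S,3R,9R)-9-(tert-butyldimethylsilyloxy)-3-hydroxy-N-methoxy-N,2-dimethyldecanamide | CON(C)C(=O)[C@@H](C)[C@H](O)CCCCC[C@@H](C)O[Si](C)(C)C(C)(C)C
F7 | step 31 | chloromethyl ketone C40–C50 (40-Cl; C41 ketone; 43-OH; 49-OTBS; 42,43-syn) | ClCC(=O)[C@@H](C)[C@H](O)CCCCC[C@@H](C)O[Si](C)(C)C(C)(C)C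
F8 | step 13 | 4,4-dibromo-alkene C4–C18 (penta-OTBS, C17 ketone) | BrC(Br)=CC[C@H](O[Si](C)(C)C(C)(C)C)C[C@@H](O[Si](C)(C)C(C)(C)C)C[C@H](O[Si](C)(C)C(C)(C)C)C[C@@H](O[Si](C)(C)C(C)(C)C)C[C@H](O[Si](C)(C)C(C)(C)C)CC(=O)CC
F9 | step 13 | (Z)-C4 vinyl bromide C4–C18 (penta-OTBS, C17 ketone) | Br/C(C)=C\C[C@H](O[Si](C)(C)C(C)(C)C)C[C@@H](O[Si](C)(C)C(C)(C)C)C[C@H](O[Si](C)(C)C(C)(C)C)C[C@@H](O[Si](C)(C)C(C)(C)C)C[C@H](O[Si](C)(C)C(C)(C)C)CC(=O)CC
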